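**The leftover.** At 4.3 min the birch run read 0.359 M of Z, so 0.641 M of X stood unconverted, yet the last interval added 0.0180 M.

| flask | X | Q | time |
|---|---|---|---|
| birch | 1.00 M | 2.00 M |  |
| alder | 0.600 M | 1.60 M |  |
| elm | 3.00 M | 2.00 M |  |
| maple | 1.00 M | 1.00 M |  |
| cedar | 0.330 M | 6.00 M | 4.3 min |

| run | time / min | [Z] / M |
|---|---|---|
| birch run | 0.15 | 0.039 |
| birch run | 0.47 | 0.103 |
| birch run | 0.90 | 0.171 |
| birch run | 1.4 | 0.241 |
| birch run | 2.0 | 0.283 |
| birch run | 2.7 | 0.322 |
| birch run | 3.5 | 0.341 |
| birch run | 4.3 | 0.359 |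
| alder run | 0.15 | 0.018 |
| alder run | 0.47 | 0.055 |
| alder run | 0.90 | 0.095 |
| alder run | 1.4 | 0.127 |
| alder run | 2.0 | 0.150 |
| alder run | 2.7 | 0.182 |
| alder run | 3.5 | 0.190 |
| alder run | 4.3 | 0.201 |
| elm run | 0.15 | 0.108 |
| elm run | 0.47 | 0.299 |
| elm run | 0.90 | 0.490 |
| elm run | 1.4 | 0.639 |
| elm run | 2.0 | 0.755 |
| elm run | 2.7 | 0.841 |
| elm run | 3.5 | 0.886 |
| elm run | 4.3 | 0.910 |
| maple run | 0.15 | 0.024 |
| maple run | 0.47 | 0.067 |
| maple run | 0.90 | 0.111 |
| maple run | 1.4 | 0.152 |
| maple run | 2.0 | 0.190 |
| maple run | 2.7 | 0.219 |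
| maple run | 3.5 | 0.235 |
| maple run | 4.3 | 0.250 |

(readings scatter by 0.003 M)

- Overall: X + Q -> Z.
- Constant volume, constant temperature.
- The analysis sees a species whether free or bound.
- "The second partner" is Q.
- An order is taken over about fifteen percent of the charge, up and down.

- the exponent of [Q] in the starting rate at the charge of the birch run (at the point where two percent of the X have become Z)
- the exponent of [X] in the starting rate at the charge of the birch run (at the point where two percent of the X have become Z) (one fixed amount of Z, the same in the runs compared)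
- Z in the cedar run at 4.3 min, as a share of the X charged

**Per-X rates.** I pictured Z forming at a per-X rate a and returning at a rate b. The first birch reading gave a = 0.260 min⁻¹. On a flat curve, the share of X turned is a over a plus b, so the last birch share of 35.9% gave a plus b = 0.724 min⁻¹. The curve was not quite flat, and one correction made that 0.692 min⁻¹. Its inverse is τ = 1.44 min, the flask's lifetime or relaxation time. The share at time t is then a times τ, times one minus exp(−t/τ). For b, birch gave 0.432 min⁻¹.

**Maple test.** I carried b to the maple run. Its first reading gave a = 0.160 min⁻¹, so τ = 1.69 min. The predicted maple share at 4.3 min was 24.9%, and the reading gave 25.0%.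

**Cedar first.** In cedar, [Q] stands 18.2 times above [X]. I assumed that a held constant through the run, and no earlier run tested this at such a charge. First readings of birch and maple gave a [Q] exponent of 0.700. Scaling a to cedar's [Q] gave 0.561 min⁻¹ and a share of 55.7%.

**Weak link.** That exponent rested on a maple reading of 0.024 M with a scatter of 0.003 M. Second readings gave 0.620, and for [X], elm against birch gave 0.970. Cedar's a became 0.514 min⁻¹, its τ 1.06 min. I committed to a lower share than before, 53.4%.

**The result.** The forecast gave 0.64, 0.92 and a cedar share of 55%, above mine, reading that the flask “behaves like a reversible reaction or a dying process”. The flask gave 0.68, 1.0 and 56.4%.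

    X + Q ⇌ Z (0.2694 M⁻¹ min⁻¹, 0.2640 min⁻¹)
    2 Q → Oz (0.1230 M⁻¹ min⁻¹)
    2 Q ⇌ Q2, settled at all times (0.5720 M⁻¹)

**Lost Q.** Cedar's τ made 4.3 min worth 4.06 lifetimes, more than maple's 2.54. In my picture, 1.71% of the cedar gap then remained. But that picture held a constant, and with it [Q]. With the step in which two Q make Oz, cedar stood at 56.4%; without it, at 63.1%. That step cost cedar 6.7 percentage points.

Readings and results stem from a simulated flask from invented constants, and the scatter is random.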